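**Retrosynthetic overview**
1. The target is 2-methoxy-6-nonadecyl-1,4-benzoquinone (C1=O, C2–OMe, C3–H, C4=O, C5–H, C6–chain). The C1 oxygen is added last, by para-oxidation of 3-methoxy-5-nonadecylphenol 16 (OH on C4).
2. 16 comes from the mono-silylated 5-nonadecylresorcinol 14 by O-methylation of the free OH (on C2) and desilylation (on C4).
3. 14 comes from a Danheiser benzannulation of 3-nonadecylcyclobutenone 5 with siloxyalkyne 9. The alkyne is the C3–C4 unit (H–C≡C–O); the cyclobutenone supplies C5, C6 (with the chain), C1 and C2 (its carbonyl carbon). The new bonds are C2–C3 and C4–C5, and the temporary C2–C5 bond of the four-membered ring is lost. The six-membered ring, the only ring of the target, is formed here.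
4. Enabling feature: the oxygens on C2 and C4 are meta, with C3–H between them and the chain on C6 meta to both (a 5-alkylresorcinol pattern). C2–O is thus a latent ketene carbonyl and C4–O a latent ynol ether oxygen, and the free para position C1 can be oxidised afterwards.
5. 5 comes from 1-bromononadecane and 3-ethoxycyclobutenone; 9 comes from acetylene.

Key step: step 3

Remark: 3-ethoxycyclobut-2-en-1-one (2) is taken as a catalogue compound; the fallback to step 1 reaches 5 without it.

Step 1
Reactants: 1 1-bromononadecane; 2 3-ethoxycyclobut-2-en-1-one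
Product: 5 3-nonadecylcyclobut-2-en-1-one, via nonadecylmagnesium bromide 3 (not isolated), via carbinol 4 (not isolated)
Conditions: Mg turnings, I2 (cat.), THF, reflux; then 2, THF, −40 → 0 °C; then 2 M HCl, 0 °C → rt
Reagents that add atoms: magnesium, [Mg] (held only in 3); water, O
Why: Grignard formation, 1,2-addition to the carbonyl of the vinylogous ester and acid-promoted hydrolysis with allylic transposition (Stork–Danheiser sequence) should give the 3-alkylcyclobutenone, in which no stereocentre remains.

Step 2
Reactants: 6 acetylene
Product: 9 (ethynyloxy)tri(propan-2-yl)silane, via lithium acetylide 7 (not isolated), via lithium ethynolate 8 (not isolated)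
Conditions: HC≡CH (excess), n-BuLi, THF, −78 °C; added to t-BuOOLi (from t-BuOOH, LiN(SiMe3)2), THF, −78 → −20 °C; then i-Pr3SiOTf, −78 → 0 °C
Reagents that add atoms: butyllithium, [Li]CCCC (lithium held only in 7 and 8); tert-butyl hydroperoxide, CC(C)(C)OO; triisopropylsilyl trifluoromethanesulfonate, CC(C)[Si](C(C)C)(C(C)C)OS(=O)(=O)C(F)(F)F
Why: Oxidation of a lithium acetylide with lithium tert-butyl peroxide should give the lithium ynolate, which the bulky silyl triflate should trap on oxygen (ynolate O-silylation), while excess acetylene and low temperature hold back disproportionation of the mono-acetylide.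

Step 3
Reactants: 5 3-nonadecylcyclobut-2-en-1-one; 9 (ethynyloxy)tri(propan-2-yl)silane
Product: 14 3-nonadecyl-5-{[tri(propan-2-yl)silyl]oxy}phenol, via vinylketene 10 (not isolated), via alkenylcyclobutenone 11 (not isolated), via dienylketene 12 (not isolated), via cyclohexadienone 13 (not isolated)
Conditions: 9 (1.3 equiv), toluene, argon, 80 °C, 4 h, then 110 °C, 2 h
Reagents that add atoms: none
Why: At 80 °C 5 should open by a 4π-electrocyclic reaction to vinylketene 10, whose ketene C=C adds to the electron-rich alkyne 9 in a [2+2] cycloaddition to give 11; a second 4π opening gives dienylketene 12, which closes by 6π-electrocyclisation to 13 and tautomerises to 14. The closest known reaction type is the Danheiser benzannulation of 3-alkylcyclobutenones with trialkylsilyloxyalkynes. The transient four-membered ring of 11 closes by [2+2] cycloaddition and the six-membered ring by thermal disrotatory 6π-electrocyclisation, so that the alkyne is in effect inserted into the C(=O)–CH bond of 5. No stereocentre is set, because the sp3 carbon of racemic 11 is lost in the next ring opening. The step needs regioselectivity in the [2+2] event, and polarity secures it: the nucleophilic CH terminus of the ynol silyl ether bonds to the electrophilic ketene carbonyl carbon and the silyloxy carbon to the ketene α-carbon, which places the two oxygens meta with a C–H between them and the chain meta to both. Because the free OH comes from the ketene and the silyl ether from the alkyne, the two oxygens leave the step differentiated.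

Step 4
Reactants: 14 3-nonadecyl-5-{[tri(propan-2-yl)silyl]oxy}phenol
Product: 15 (3-methoxy-5-nonadecylphenoxy)tri(propan-2-yl)silane
Conditions: MeI, K2CO3, acetone, 50 °C
Reagents that add atoms: iodomethane, CI
Why: Williamson O-methylation should take place at the only free phenol, and the hindered aryl triisopropylsilyl ether should survive K2CO3 in acetone.

Step 5
Reactants: 15 (3-methoxy-5-nonadecylphenoxy)tri(propan-2-yl)silane
Product: 16 3-methoxy-5-nonadecylphenol
Conditions: Bu4NF, THF, 0 °C; dilute HCl quench
Reagents that add atoms: none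
Why: Fluoride-induced cleavage of the aryl silyl ether should free the phenol on the alkyne-derived carbon and leave the methyl ether untouched.

Step 6
Reactants: 16 3-methoxy-5-nonadecylphenol
Product: 17 2-methoxy-6-nonadecylcyclohexa-2,5-diene-1,4-dione
Conditions: (KSO3)2NO (2.5 equiv), KH2PO4 buffer, H2O/CH2Cl2, methyltrioctylammonium chloride (cat.), rt
Reagents that add atoms: dipotassium nitrosodisulfonate (Fremy's salt), [K+].[K+].[O-]S(=O)(=O)N([O])S(=O)(=O)[O-]
Why: In the Teuber oxidation the nitrosodisulfonate radical should abstract the phenolic hydrogen and a second radical should attack the free para carbon between the methoxy- and alkyl-bearing carbons, which gives the para-quinone as in known oxidations of 3-methoxy-5-alkylphenols.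

**Compound list**
1 | 1-bromononadecane | CCCCCCCCCCCCCCCCCCCBr | starting material
2 | 3-ethoxycyclobut-2-en-1-one | CCOC1=CC(=O)C1 | starting material
3 | nonadecylmagnesium bromide (formed in the flask, step 1) | CCCCCCCCCCCCCCCCCCC[Mg]Br | intermediate
4 | 3-ethoxy-1-nonadecylcyclobut-2-en-1-ol, racemic (formed in the flask, step 1) | CCCCCCCCCCCCCCCCCCCC1(O)C=C(OCC)C1 | intermediate
5 | 3-nonadecylcyclobut-2-en-1-one | CCCCCCCCCCCCCCCCCCCC1=CC(=O)C1 | intermediate
6 | acetylene (ethyne) | C#C | starting material
7 | lithium acetylide (formed in the flask, step 2) | [Li]C#C | intermediate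
8 | lithium ethynolate (formed in the flask, step 2) | [Li]OC#C | intermediate
9 | (ethynyloxy)tri(propan-2-yl)silane | C#CO[Si](C(C)C)(C(C)C)C(C)C | intermediate
10 | 3-methylidenedocos-1-en-1-one, the vinylketene (formed in the flask, step 3) | CCCCCCCCCCCCCCCCCCCC(=C)C=C=O | intermediate
11 | 4-(henicos-1-en-2-yl)-3-{[tri(propan-2-yl)silyl]oxy}cyclobut-2-en-1-one, racemic (formed in the flask, step 3) | CCCCCCCCCCCCCCCCCCCC(=C)C1C(=O)C=C1O[Si](C(C)C)(C(C)C)C(C)C | intermediate
12 | (3E)-5-methylidene-3-{[tri(propan-2-yl)silyl]oxy}tetracosa-1,3-dien-1-one, the dienylketene with the ketenyl and alkenyl groups cis (formed in the flask, step 3) | C(/C=C=O)(O[Si](C(C)C)(C(C)C)C(C)C)=C/C(=C)CCCCCCCCCCCCCCCCCCC | intermediate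
13 | 5-nonadecyl-3-{[tri(propan-2-yl)silyl]oxy}cyclohexa-2,4-dien-1-one (formed in the flask, step 3) | CCCCCCCCCCCCCCCCCCCC1=CC(O[Si](C(C)C)(C(C)C)C(C)C)=CC(=O)C1 | intermediate
14 | 3-nonadecyl-5-{[tri(propan-2-yl)silyl]oxy}phenol | CCCCCCCCCCCCCCCCCCCc1cc(O)cc(O[Si](C(C)C)(C(C)C)C(C)C)c1 | intermediate
15 | (3-methoxy-5-nonadecylphenoxy)tri(propan-2-yl)silane | CCCCCCCCCCCCCCCCCCCc1cc(OC)cc(O[Si](C(C)C)(C(C)C)C(C)C)c1 | intermediate
16 | 3-methoxy-5-nonadecylphenol | CCCCCCCCCCCCCCCCCCCc1cc(OC)cc(O)c1 | intermediate
17 | 2-methoxy-6-nonadecylcyclohexa-2,5-diene-1,4-dione | CCCCCCCCCCCCCCCCCCCC1=CC(=O)C=C(OC)C1=O | target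

**Step count and risks**
Total: 6 steps. Longest linear sequence: 5 steps (1 → 3 → 4 → 5 → 6, from 1-bromononadecane); step 2 is a one-step branch.

Step 2 (most likely to fail). Monolithium acetylide may disproportionate to insoluble Li2C2 before it is oxidised, and the parent ynolate may be silylated on carbon instead of oxygen. The fallback carries a C-silyl blocking group through the annulation. The same oxidation and O-silylation (n-BuLi; t-BuOOLi; i-Pr3SiOTf, THF) would be run on a true terminal alkyne, commercial ethynyltrimethylsilane, to give triisopropyl{[(trimethylsilyl)ethynyl]oxy}silane F1. The fallback sets out from 5, which would be heated with F1 as in step 3 to give 5-nonadecyl-3-{[tri(propan-2-yl)silyl]oxy}-2-(trimethylsilyl)phenol F2. Ipso-protodesilylation of this electron-rich arylsilane (CF3CO2H, CH2Cl2, 0 °C) should then come back to the route at 14.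

Step 3. The terminal siloxyalkyne may decay at 80–110 °C (1,3-silyl shift to a silylketene, oligomerisation) faster than 5 opens, or vinylketene 10 may be consumed by acylation of the product phenol before the [2+2] event. The fallback is the photochemical Wolff version of the benzannulation, which forms the same two ring bonds but generates 10 at room temperature. It sets out from 1:
- alkylation of methyl acetoacetate (NaH, THF/DMF) would give methyl 2-acetylhenicosanoate F3;
- Krapcho dealkoxycarbonylation (LiCl, wet DMSO, 150 °C) would give docosan-2-one F4;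
- Mannich-type α-methylenation at the more substituted α-carbon (paraformaldehyde, N-methylanilinium trifluoroacetate, THF, reflux) would give 3-methylidenedocosan-2-one F5;
- detrifluoroacetylative Regitz diazo transfer (LiN(SiMe3)2, CF3CO2CH2CF3, THF, −78 °C, passing through 1,1,1-trifluoro-5-methylidenetetracosane-2,4-dione F6; then MsN3, Et3N, H2O, MeCN) would give 1-diazo-3-methylidenedocosan-2-one F7.

Irradiation of F7 with 9 (254 nm, ClCH2CH2Cl, rt, then 80 °C) should pass through 10 to 13 and come back to the route at 14.

Step 1. The Grignard reagent may enolise the vinylogous ester 2 instead of adding to it, and the strained enone may open during the acid treatment. The fallback builds the four-membered ring by ketene cycloaddition and sets out from 1. Alkylation of lithium acetylide–ethylenediamine complex (LiC≡CH·H2NCH2CH2NH2, DMSO, rt) would give henicos-1-yne F8. [2+2] cycloaddition with dichloroketene (Cl3CCOCl, Zn/Cu couple, Et2O/DME, reflux) would give 4,4-dichloro-3-nonadecylcyclobut-2-en-1-one F9. Reductive dechlorination (Zn dust, AcOH, TMEDA, EtOH, 0 °C) should come back to the route at 5.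

**Further compounds**
F1 | step 2 | triisopropyl{[(trimethylsilyl)ethynyl]oxy}silane | C[Si](C)(C)C#CO[Si](C(C)C)(C(C)C)C(C)C
F2 | step 2 | 5-nonadecyl-3-{[tri(propan-2-yl)silyl]oxy}-2-(trimethylsilyl)phenol | CCCCCCCCCCCCCCCCCCCc1cc(O)c([Si](C)(C)C)c(O[Si](C(C)C)(C(C)C)C(C)C)c1
F3 | step 3 | methyl 2-acetylhenicosanoate (racemic) | CCCCCCCCCCCCCCCCCCCC(C(C)=O)C(=O)OC
F4 | step 3 | docosan-2-one | CCCCCCCCCCCCCCCCCCCCC(C)=O
F5 | step 3 | 3-methylidenedocosan-2-one | CCCCCCCCCCCCCCCCCCCC(=C)C(C)=O
F6 | step 3 | 1,1,1-trifluoro-5-methylidenetetracosane-2,4-dione | CCCCCCCCCCCCCCCCCCCC(=C)C(=O)CC(=O)C(F)(F)F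
F7 | step 3 | 1-diazo-3-methylidenedocosan-2-one | CCCCCCCCCCCCCCCCCCCC(=C)C(=O)C=[N+]=[N-]
F8 | step 1 | henicos-1-yne | CCCCCCCCCCCCCCCCCCCC#C
F9 | step 1 | 4,4-dichloro-3-nonadecylcyclobut-2-en-1-one | CCCCCCCCCCCCCCCCCCCC1=CC(=O)C1(Cl)Cl
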